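**Plan**

- The 1,2-dioxan-3-ol is a cyclic peroxyhemiketal: O1–O2 sits between C3 (hemiketal carbon, Me/OH) and C6 (fully substituted carbon), which are 1,4-related through C4–C5. Cutting C3–O2 and C6–O1 and joining C3 to C6 gives a tertiary cyclobutanol (carbinol C = C3, quaternary ring C = C6, CHMe = C4, CH2 = C5).
- Further cuts: C3–CH3 (methyl addition to a cyclobutanone), C4–CH3 (auxiliary-controlled methylation), the four-membered ring back to a methyl ketone (cyclopropyl sulfonium ylide spiroannulation), the side-chain C–CH3 (asymmetric conjugate addition), the enone C=C (Wittig) and the aryl–alkyne bond (Sonogashira).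
- Forward: chain (steps 1–4), cyclobutane (5), its two methyl groups (6–9), Z-alkene (10), and last the peroxide ring, the only ring of the target (11).
- Stereochemistry: side-chain methyl centre from Cu/Josiphos conjugate addition; C4 from SAMP alkylation; Z-alkene from Lindlar reduction; C3 thermodynamic (anomeric).
- C6 is formed by O2 capture of a planar radical and is not controlled: the target and its C6 epimer are both expected and are separated. The carbinol and quaternary centres of the cyclobutanol are stereo-mixtures that the key step erases.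

Key step: step 11

Assumption: the sense of induction of (R,S)-Josiphos (step 4) and of SAMP on a cyclobutanone hydrazone (step 7) is taken by analogy with linear enones and with cyclohexanone; if either proves opposite, the enantiomeric ligand or RAMP is used without other change.

**Step 1**
Reactants: 1 non-8-yn-1-ol; 2 iodobenzene
Product: 3 9-phenylnon-8-yn-1-ol
Conditions: PdCl2(PPh3)2 (2 mol %), CuI (4 mol %), Et3N, THF, rt
Reagents that add atoms: none
Why: Sonogashira coupling of a terminal alkyne with an aryl iodide runs at room temperature and tolerates the free primary alcohol; no stereocentre is formed.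

**Step 2**
Reactants: 3 9-phenylnon-8-yn-1-ol
Product: 4 9-phenylnon-8-ynal
Conditions: TEMPO (10 mol %), PhI(OAc)2 (1.1 equiv), CH2Cl2, rt
Reagents that add atoms: none
Why: Oxoammonium (TEMPO) oxidation of a primary alcohol should stop at the aldehyde and leave the internal alkyne untouched.

**Step 3**
Reactants: 4 9-phenylnon-8-ynal; 5 1-(triphenylphosphoranylidene)propan-2-one
Product: 6 (3E)-12-phenyldodec-3-en-11-yn-2-one
Conditions: CH2Cl2, 40 °C
Reagents that add atoms: none
Why: Wittig olefination with the stabilised acetyl ylide should give the E-enone selectively.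

**Step 4**
Reactants: 6 (3E)-12-phenyldodec-3-en-11-yn-2-one
Product: 7 (4R)-4-methyl-12-phenyldodec-11-yn-2-one
Conditions: MeMgBr (1.2 equiv), CuBr·SMe2 (5 mol %), (R,S)-Josiphos (6 mol %), t-BuOMe, −75 °C; aqueous work-up
Reagents that add atoms: methylmagnesium bromide, C[Mg]Br
Why: Copper-catalysed asymmetric conjugate addition of a Grignard reagent to a linear aliphatic enone; the ferrocenyl diphosphine controls the face of methyl delivery and should set the methyl-bearing centre as R, the unactivated internal alkyne being inert at −75 °C.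

**Step 5**
Reactants: 7 (4R)-4-methyl-12-phenyldodec-11-yn-2-one; 8 cyclopropyldiphenylsulfonium tetrafluoroborate
Product: 10 2-methyl-2-[(2R)-2-methyl-10-phenyldec-9-yn-1-yl]cyclobutan-1-one (both C2 epimers), via oxaspiropentane 9 (not isolated)
Conditions: KOH (powder), DMSO, 25 °C; then aq. HBF4, Et2O, rt
Reagents that add atoms: none
Why: Cyclopropyl sulfonium ylide spiroannulation: the reversibly formed ylide adds to the ketone to give oxaspiropentane 9, whose acid-induced cyclopropylcarbinyl-to-cyclobutyl shift should give the 2,2-disubstituted cyclobutanone; the quaternary centre forms as both epimers, which is harmless because it becomes the planar radical centre in step 11.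

**Step 6**
Reactants: 10 2-methyl-2-[(2R)-2-methyl-10-phenyldec-9-yn-1-yl]cyclobutan-1-one; 11 SAMP, (2S)-2-(methoxymethyl)pyrrolidin-1-amine
Product: 12 SAMP hydrazone of 10
Conditions: neat, 60 °C
Reagents that add atoms: none
Why: Condensation of the strained, electrophilic cyclobutanone with the hydrazine should give the hydrazone with the amino group anti to the quaternary carbon and syn to the only enolisable CH2.

**Step 7**
Reactants: 12 SAMP hydrazone of 10
Product: 14 (4R)-4-methyl SAMP hydrazone, via lithium azaenolate 13 (not isolated)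
Conditions: LDA (1.1 equiv), THF, 0 °C; then MeI, −95 °C to rt
Reagents that add atoms: iodomethane, CI
Why: Enders SAMP-hydrazone alkylation: the chelated azaenolate 13 is shielded on one face by the methoxymethylpyrrolidine, so MeI should enter to give the 4R centre (the sense that gives (R)-2-methylcyclohexanone), and the regiochemistry is fixed because the other α-carbon is quaternary.

**Step 8**
Reactants: 14 (4R)-4-methyl SAMP hydrazone
Product: 15 (4R)-2,4-dimethyl-2-[(2R)-2-methyl-10-phenyldec-9-yn-1-yl]cyclobutan-1-one
Conditions: sat. aq. oxalic acid, Et2O, rt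
Reagents that add atoms: water, O
Why: Two-phase oxalic acid hydrolysis of the hydrazone is mild enough to release the α-branched ketone without epimerisation (cyclobutanones enolise reluctantly) and returns the auxiliary.

**Step 9**
Reactants: 15 (4R)-2,4-dimethyl-2-[(2R)-2-methyl-10-phenyldec-9-yn-1-yl]cyclobutan-1-one
Product: 16 (4R)-1,2,4-trimethyl-2-[(2R)-2-methyl-10-phenyldec-9-yn-1-yl]cyclobutan-1-ol (mixture at C1 and C2)
Conditions: MeLi, anhydrous CeCl3, THF, −78 °C; aqueous work-up
Reagents that add atoms: methyllithium, [Li]C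
Why: Organocerium 1,2-addition to a hindered, enolisable ketone suppresses enolisation and so preserves C4; the carbinol centre forms as a mixture that is erased in step 11.

**Step 10**
Reactants: 16 (4R)-1,2,4-trimethyl-2-[(2R)-2-methyl-10-phenyldec-9-yn-1-yl]cyclobutan-1-ol
Product: 17 (4R)-1,2,4-trimethyl-2-[(2R,9Z)-2-methyl-10-phenyldec-9-en-1-yl]cyclobutan-1-ol
Conditions: H2 (1 atm), Lindlar catalyst, quinoline, EtOAc, rt, stopped at 1 equiv H2
Reagents that add atoms: none
Why: Lindlar semi-hydrogenation of the aryl alkyl alkyne is a syn addition of H2 on the poisoned surface and should give the Z-alkene; the tertiary alcohol and the saturated ring are inert.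

**Step 11**
Reactants: 17 (4R)-1,2,4-trimethyl-2-[(2R,9Z)-2-methyl-10-phenyldec-9-en-1-yl]cyclobutan-1-ol
Product: 20 (3S,4R,6S)-3,4,6-trimethyl-6-[(2R,9Z)-2-methyl-10-phenyldec-9-en-1-yl]-1,2-dioxan-3-ol, via keto radical 18 (not isolated), via hydroperoxy ketone 19 (not isolated)
Conditions: Co(acac)2 (20 mol %), O2 (1 atm), MeCN, 25–40 °C; chromatographic separation of the C6 epimers
Reagents that add atoms: dioxygen, O=O
Why: Co(II)/O2 should convert 17 into a cobalt(III) alkoxide that releases the tertiary cyclobutyloxy radical; ring strain drives β-scission of the bond to the fully substituted ring carbon to give the methyl ketone and tertiary radical 18, triplet O2 captures it, and reduction of the peroxyl radical gives hydroperoxy ketone 19, which closes to the peroxyhemiketal. The closest known reaction type is the Co(acac)2/O2 oxidative ring expansion of cyclobutanols to 1,2-dioxan-3-ols, the homologue of the cyclopropanol to 1,2-dioxolan-3-ol oxygenation. The 1,2-dioxane closes by reversible 6-exo-trig addition of the hydroperoxide oxygen to the C3 carbonyl. C4 is carried over unchanged from 17 because the ketone is never enolised; C3 is under thermodynamic control, the anomeric effect placing OH axial in the chair that has 3-Me, 4-Me and the C6 side chain equatorial, which is the target arrangement; C6 is made when O2 meets a free planar radical and nothing in the substrate controls it, so 20 and its C6 epimer are both expected and are separated. The step needs regioselective β-scission, secured by the quaternary ring carbon (tertiary versus secondary radical), and chemoselectivity over the Z-styrene, expected because no hydride or silane is present and O2 capture of 18 is far faster than radical addition to a 1,2-disubstituted alkene. The carbinol and quaternary centres of 17 are both destroyed here, so all stereoisomers of 17 converge.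

**Compound list**

1 | non-8-yn-1-ol | OCCCCCCCC#C | starting material
2 | iodobenzene | Ic1ccccc1 | starting material
3 | 9-phenylnon-8-yn-1-ol | OCCCCCCCC#Cc1ccccc1 | intermediate
4 | 9-phenylnon-8-ynal | O=CCCCCCCC#Cc1ccccc1 | intermediate
5 | 1-(triphenylphosphoranylidene)propan-2-one | CC(=O)C=P(c1ccccc1)(c1ccccc1)c1ccccc1 | starting material
6 | (3E)-12-phenyldodec-3-en-11-yn-2-one | CC(=O)/C=C/CCCCCCC#Cc1ccccc1 | intermediate
7 | (4R)-4-methyl-12-phenyldodec-11-yn-2-one | CC(=O)C[C@H](C)CCCCCCC#Cc1ccccc1 | intermediate
8 | cyclopropyldiphenylsulfonium tetrafluoroborate | C1CC1[S+](c1ccccc1)c1ccccc1.F[B-](F)(F)F | starting material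
9 | 2-methyl-2-[(2R)-2-methyl-10-phenyldec-9-yn-1-yl]-1-oxaspiro[2.2]pentane (both C2 epimers) | CC1(C[C@H](C)CCCCCCC#Cc2ccccc2)OC12CC2 | intermediate
10 | 2-methyl-2-[(2R)-2-methyl-10-phenyldec-9-yn-1-yl]cyclobutan-1-one (both C2 epimers) | CC1(C[C@H](C)CCCCCCC#Cc2ccccc2)CCC1=O | intermediate
11 | SAMP, (2S)-2-(methoxymethyl)pyrrolidin-1-amine | COC[C@@H]1CCCN1N | starting material
12 | N-[(2S)-2-(methoxymethyl)pyrrolidin-1-yl]-2-methyl-2-[(2R)-2-methyl-10-phenyldec-9-yn-1-yl]cyclobutan-1-imine | CC1(C[C@H](C)CCCCCCC#Cc2ccccc2)CCC1=NN1CCC[C@H]1COC | intermediate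
13 | lithium azaenolate of 12 (N-lithio ene-hydrazine, ring C=C towards the CH2 side) | CC1(C[C@H](C)CCCCCCC#Cc2ccccc2)CC=C1N([Li])N1CCC[C@H]1COC | intermediate
14 | (4R)-N-[(2S)-2-(methoxymethyl)pyrrolidin-1-yl]-2,4-dimethyl-2-[(2R)-2-methyl-10-phenyldec-9-yn-1-yl]cyclobutan-1-imine | CC1(C[C@H](C)CCCCCCC#Cc2ccccc2)C[C@@H](C)C1=NN1CCC[C@H]1COC | intermediate
15 | (4R)-2,4-dimethyl-2-[(2R)-2-methyl-10-phenyldec-9-yn-1-yl]cyclobutan-1-one (both C2 epimers) | CC1(C[C@H](C)CCCCCCC#Cc2ccccc2)C[C@@H](C)C1=O | intermediate
16 | (4R)-1,2,4-trimethyl-2-[(2R)-2-methyl-10-phenyldec-9-yn-1-yl]cyclobutan-1-ol (mixture at C1 and C2) | CC1(C[C@H](C)CCCCCCC#Cc2ccccc2)C[C@@H](C)C1(C)O | intermediate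
17 | (4R)-1,2,4-trimethyl-2-[(2R,9Z)-2-methyl-10-phenyldec-9-en-1-yl]cyclobutan-1-ol (mixture at C1 and C2) | CC1(C[C@H](C)CCCCCC/C=C\c2ccccc2)C[C@@H](C)C1(C)O | intermediate
18 | (3R,7R,14Z)-3,5,7-trimethyl-2-oxo-15-phenylpentadec-14-en-5-yl radical | CC(=O)[C@H](C)C[C](C)C[C@H](C)CCCCCC/C=C\c1ccccc1 | intermediate
19 | (3R,5S,7R,14Z)-5-hydroperoxy-3,5,7-trimethyl-15-phenylpentadec-14-en-2-one | CC(=O)[C@H](C)C[C@@](C)(OO)C[C@H](C)CCCCCC/C=C\c1ccccc1 | intermediate
20 | (3S,4R,6S)-3,4,6-trimethyl-6-[(2R,9Z)-2-methyl-10-phenyldec-9-en-1-yl]-1,2-dioxan-3-ol | C[C@H](CCCCCC/C=C\c1ccccc1)C[C@@]1(C)C[C@@H](C)[C@@](C)(O)OO1 | target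

**Step count**

Total steps: 11. Longest linear sequence: 11 (from non-8-yn-1-ol).

**Steps most likely to fail**

Step 11. Peroxyl and alkoxyl radicals of the chain may add to or isomerise the Z-styrene, and the tertiary radical may be diverted before O2 capture. The absent facial bias at C6 is accepted by design and handled by separation. Fallback: the peroxide ring is made before the alkene exists. Setting out from alkyne cyclobutanol 16, the same cobalt/O2 ring expansion should give alkynyl dioxanol F1 after separation from its C6 epimer. Acid-catalysed exchange in methanol (PPTS, MeOH, rt) should give methyl peroxyketal F2, which has no open hydroperoxy ketone form. Lindlar semi-hydrogenation stopped at one equivalent of H2 should give Z-alkenyl peroxyketal F3; a fully substituted dialkyl peroxide is expected to be slow to hydrogenolyse on poisoned palladium. Hydrolysis of the ketal (cat. TsOH, acetone–water, rt) rejoins the route at 20.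

Step 5. Enolisation and aldol self-condensation of methyl ketone 7, or base-induced alkyne-to-allene isomerisation, may outrun ylide addition in KOH/DMSO. Fallback: a cyclopropyl carbanion followed by a separate cationic ring expansion. Setting out from 7, addition of 1-lithiocyclopropyl phenyl sulfide (cyclopropyl phenyl sulfide, n-BuLi, THF, 0 °C, then 7 at −78 °C) should give hydroxy sulfide F4. p-TsOH in wet benzene ionises the tertiary carbinol, a cyclopropane bond migrates to the sulfur-stabilised cyclobutyl cation, and hydrolysis rejoins the route at 10.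

Step 7. Metalation and methylation of the hindered four-ring azaenolate may be slow or poorly face-selective (one of the two C2 epimers may be mismatched with the auxiliary), and the new centre may epimerise during hydrazone cleavage. Fallback: a chelated lithio-enamine of a chiral β-methoxy amine imine in place of the hydrazone, released by buffered hydrolysis. Setting out from 10, condensation with 1-methoxy-3-phenylpropan-2-amine (cat. TsOH, benzene, Dean–Stark) should give chiral imine F5. LDA (THF, −20 °C) should give lithio-enamine F6, and MeI at −78 °C should give methylated imine F7, the amine enantiomer being chosen to give 4R. Hydrolysis in AcOH/NaOAc buffer (water–pentane, rt) rejoins the route at 15.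

**Further compounds**

F1 | step 11 | (3S,4R,6S)-3,4,6-trimethyl-6-[(2R)-2-methyl-10-phenyldec-9-yn-1-yl]-1,2-dioxan-3-ol | C[C@H](CCCCCCC#Cc1ccccc1)C[C@@]1(C)C[C@@H](C)[C@@](C)(O)OO1
F2 | step 11 | (3S,4R,6S)-3-methoxy-3,4,6-trimethyl-6-[(2R)-2-methyl-10-phenyldec-9-yn-1-yl]-1,2-dioxane | C[C@H](CCCCCCC#Cc1ccccc1)C[C@@]1(C)C[C@@H](C)[C@@](C)(OC)OO1
F3 | step 11 | (3S,4R,6S)-3-methoxy-3,4,6-trimethyl-6-[(2R,9Z)-2-methyl-10-phenyldec-9-en-1-yl]-1,2-dioxane | C[C@H](CCCCCC/C=C\c1ccccc1)C[C@@]1(C)C[C@@H](C)[C@@](C)(OC)OO1
F4 | step 5 | (4R)-4-methyl-12-phenyl-2-[1-(phenylsulfanyl)cyclopropyl]dodec-11-yn-2-ol (both C2 epimers) | CC(O)(C[C@H](C)CCCCCCC#Cc1ccccc1)C1(Sc2ccccc2)CC1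
F5 | step 7 | N-(1-methoxy-3-phenylpropan-2-yl)-2-methyl-2-[(2R)-2-methyl-10-phenyldec-9-yn-1-yl]cyclobutan-1-imine (the amine auxiliary, a single enantiomer, is drawn without its configuration in F5–F7) | CC1(C[C@H](C)CCCCCCC#Cc2ccccc2)CCC1=NC(COC)Cc1ccccc1
F6 | step 7 | lithio-enamine of F5 | CC1(C[C@H](C)CCCCCCC#Cc2ccccc2)CC=C1N([Li])C(COC)Cc1ccccc1
F7 | step 7 | (4R)-N-(1-methoxy-3-phenylpropan-2-yl)-2,4-dimethyl-2-[(2R)-2-methyl-10-phenyldec-9-yn-1-yl]cyclobutan-1-imine | CC1(C[C@H](C)CCCCCCC#Cc2ccccc2)C[C@@H](C)C1=NC(COC)Cc1ccccc1
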